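**Remark on numbering.** Ring A is C1–C6 (C1 bears the hydroxyl, C6 the ether oxygen) and ring B is C1'–C6' (C1' bears the ether oxygen, C2' the hydroxyl). The same locants are used for the corresponding carbons of every intermediate, including the cyclohexanone ring of 3 and 4 (carbonyl carbon = C1, aryloxy-bearing carbon = C6), although the systematic names of 3 and 4 number that carbon as 2. Compounds 1 and 2 are assumed to be purchasable.

## Analysis of the target

The target is a diphenyl ether: two benzene rings, ring A and ring B, joined by a single oxygen between C6 and C1'. It has no further ring and no stereocentre, so the problem is entirely one of regiochemistry. Ring A carries a hydroxyl at C1 and bromine at C2 and C4; ring B carries a hydroxyl at C2' and bromine at C3', C5' and C6'. Four of the five bromines (C2, C4, C3', C5') lie ortho or para to a hydroxyl and can be placed by phenol-directed substitution, whereas C6'–Br is meta to the C2' hydroxyl and has to be present from the start. The sensitive groups are the two electron-rich phenols, which oxidize and over-brominate easily, and the five aryl bromides, which exclude reducing conditions, organolithium reagents and most transition-metal couplings once they are in place. The hard bond is the ether: at C1' it sits between two ortho substituents (C2'–O and C6'–Br) and at C6 next to C1–OH, so an aryl–oxygen coupling would be hindered on both sides and would have to spare C–Br bonds. The strategy rests on ring A. A phenol with bromine at exactly the ortho (C2) and para (C4) carbons and an aryloxy group at the other ortho carbon (C6) is what a 2-aryloxycyclohexanone should become on bromination and dehydrobromination. Ring A can therefore be carried as a saturated ketone and the C6–O bond made by substitution at an sp3 carbon.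

## Retrosynthetic reasoning

**8 to 7 (C3'–Br).** The last bond made is C3'–Br. In 7 the C2' hydroxyl has only one free ortho or para position, C3', because C1' carries the ether oxygen and C5' a bromine. C4' is meta to that hydroxyl, and ring A has no free activated position. The substrate therefore dictates the regiochemistry, and the forward reaction only has to deliver one equivalent of electrophilic bromine to a free phenol.

**7 to 6 (O–CH3 at C2').** The C2' hydroxyl of 7 is traced back to the methyl ether of 6. The cap is needed earlier for three reasons:
- it makes 1 a monophenol, so only the C1' oxygen can be alkylated;
- it keeps the C2' oxygen from adding to the ketone of 3;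
- as a donor lying in the ring plane it sends the first ring B bromination para to itself, to C5'.

A methyl group is chosen because it withstands bromine and strong acid. The forward step is a Lewis-acid ether cleavage that must leave the diaryl ether and four C–Br bonds untouched.

**6 to 3 (C2–Br, C4–Br, C5'–Br, and the aromaticity of ring A).** The central disconnection removes three C–Br bonds and returns ring A to the oxidation level of a cyclohexanone. It is placed here, and not at the diaryl ether of 6, because an aryl–oxygen coupling would face double ortho hindrance and competing C–Br bonds. In 3 the same oxygen is attached to a saturated, carbonyl-activated carbon. The carbonyl carbon maps onto C1–OH and its two α-carbons onto C2 and C6. Forward, a single halogenating reagent has to brominate both α-carbons, lose acid twice to aromatize, substitute the new phenol at C2 and C4, and substitute ring B at C5'. It must leave C3, C5, C3' and C4' alone and must not cleave the C6–O bond before ring A is aromatic.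

**3 to 1 + 2 (C6–O).** The ether of 3 is cut between the phenol oxygen of 1 and the chlorine-bearing carbon of 2. Phenol 1 already holds C6'–Br and the C2' methoxy group in the contiguous 1,2,3-arrangement, which electrophilic substitution could not set up, and 2 supplies all six carbons of ring A. The forward reaction is an SN2 displacement by a doubly ortho-substituted phenoxide at a secondary but activated carbon, under a base mild enough that 2 neither self-condenses nor rearranges.

## Alternatives that were turned down

**Alternative 1:** Here ring B, not ring A, is built from a saturated precursor. The disconnection is the C1'–C2' bond of a cyclohexane-1,3-dione. In the forward direction a hindered alkoxide base deprotonates the aryloxy-bearing methylene of the keto ester A1 (methyl 6-(2-methoxyphenoxy)-5-oxohexanoate). The enolate closes onto the ester carbonyl in a Claisen (Dieckmann-type) condensation to give the dione A2 (2-(2-methoxyphenoxy)cyclohexane-1,3-dione).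
- For: the closure is a six-membered acylation driven by formation of the stabilized dione enolate. A2 is symmetric about C1', so one carbonyl can become C2'–OH and the other, through the vinylogous acid bromide, C6'–Br. The ether is again made at an sp3 carbon.
- Against: A1 is not purchasable and needs two or three steps of its own (an α-halo ketone from a glutaric half ester, then O-alkylation). After A2 one carbonyl still has to be turned into a vinyl bromide, ring B aromatized, the ring A hydroxyl freed and four positions brominated, so the route is roughly twice as long. The aromatization of an α-aryloxy enone is of the same kind, and as uncertain, as the key step chosen here.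
- Comparison: its one stronger point is that C6'–Br originates from a carbonyl rather than from a purchased bromophenol. The chosen route answers this by taking that bromine from 1 at no cost in steps.

**Alternative 2:** The disconnection removes the O–C1' and C6'–Br bonds together by aryne chemistry. A fluoride source releases the silylaryne A4 (3-(trimethylsilyl)benzyne) from the bis-silyl triflate A3 (2,6-bis(trimethylsilyl)phenyl trifluoromethanesulfonate). The phenoxide A5 (potassium 2-methoxyphenoxide) adds to the aryne carbon next to silicon, and the aryl anion is trapped by a positive-bromine donor to give the silane A6 ([3-bromo-2-(2-methoxyphenoxy)phenyl]trimethylsilane).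
- For: the most hindered bond is formed without a transition metal, both of its ortho neighbours are set in one operation, and two aromatic pieces are joined convergently.
- Against: the site of phenoxide attack depends on a balance between aryne distortion by silicon, which favours the adjacent carbon, and the bulk of the trimethylsilyl group, which favours the remote one, so the wrong regioisomer is a real prospect. Protonation of the aryl anion competes with bromine transfer. A3 needs several steps. The aryl–silicon bond at C2' is not yet a hydroxyl and needs ipso-borylation and oxidation, or a similar exchange, before the hydroxyl-directed brominations can follow.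
- Comparison: its strength is the controlled oxygen/oxygen/bromine pattern around C1'. The chosen route obtains that pattern directly from 1 and is shorter and surer in regiochemistry.

**Alternative 3:** Both hydroxyls are traced back to formyl groups. In the dialdehyde A7 (3-bromo-2-(2-formylphenoxy)benzaldehyde) the formyl groups first activate the nucleophilic aromatic substitution that makes the diaryl ether, from an ortho-fluorobenzaldehyde and a salicylaldehyde-type phenoxide. A peracid then inserts oxygen into both aryl–CHO bonds with aryl migration (Baeyer–Villiger/Dakin), and methanolysis of the two formates gives the bisphenol A8 (3-bromo-2-(2-hydroxyphenoxy)phenol). Fourfold bromination of A8 at the ortho and para positions of its two hydroxyls would complete the target.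
- For: every reaction type is established for hydroxylated diphenyl ethers, and the ether is made without a metal. The sequence needs three operations, one fewer than the chosen route, and no protecting group, because all four bromination sites are activated alike. On step count and on precedent this alternative is at least as strong as the chosen one.
- Against: the substitution must occur at a fluorine-bearing carbon flanked by formyl and bromine, with a phenoxide that is itself deactivated by an ortho-formyl group, so forcing conditions are needed. Oxygen insertion must proceed twice with aryl rather than hydrogen migration. On ring B the migrating carbon lies next to an aryloxy group twisted out of conjugation and meta to bromine, so oxidation to the carboxylic acid is the likely leak.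
- What the chosen strategy offers instead: the ether is formed at a saturated, carbonyl-activated carbon under mild base. No peracid and no question of migratory aptitude arise. Bromine is the only oxidant and the only halogen source. The capped C2' oxygen lets ring B be brominated in two controlled stages, C5' first and C3' last.

Key step: step 2

## Route

Step 1
Reactants: 1 2-bromo-6-methoxyphenol; 2 2-chlorocyclohexan-1-one (racemic)
Product: 3 2-(2-bromo-6-methoxyphenoxy)cyclohexan-1-one (racemate)
Conditions: K2CO3, KI (cat.), acetone, reflux
Reagents that add atoms: none
Why: Williamson ether synthesis by SN2 displacement at the carbonyl-activated α-carbon, helped by in situ Finkelstein exchange of chloride for iodide; the phenoxide is a weak base, so Favorskii rearrangement and elimination of 2 should stay minor. The new stereocentre forms as a racemate and is erased in step 2.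

Step 2
Reactants: 3 2-(2-bromo-6-methoxyphenoxy)cyclohexan-1-one
Product: 6 2,4-dibromo-6-(2,3-dibromo-6-methoxyphenoxy)phenol, via dibromo ketone 4 (not isolated), via aryloxyphenol 5 (not isolated)
Conditions: Br2 (3 equiv), AcOH, 20 °C; 80 °C, N2 sweep; then Br2 (2 equiv), 20 to 60 °C
Reagents that add atoms: bromine, BrBr
Why: HBr released by the first substitution catalyses enolization of 3, so that bromine enters at both α-carbons (C2 and the aryloxy-bearing C6) while ring B, an anisole, is brominated para to its methoxy group at C5'; the resulting 4 already has the oxidation level of a phenol. On warming, 4 should lose HBr twice, first from C6, where the bromide is part of an α-bromo ether and ionizes readily, then from C2 through the dienol of the resulting enone, whose allylic bromide leaves with aromatization; the former carbonyl carbon thereby becomes C1–OH of 5. The second charge of bromine then substitutes 5 at C2 and C4, ortho and para to the new hydroxyl, by electrophilic aromatic substitution. The closest known reaction type is the polybromination and dehydrobromination of cyclohexanones to bromophenols, of which the conversion of 2,2,6,6-tetrabromocyclohexanone into 2,6-dibromophenol is the textbook case. No ring is closed and no stereocentre is created; the single stereocentre of 3 disappears. Three selectivities are needed: no bromine at C3 or C5, served by adding bromine in two charges so that little free bromine is present while enone and dienol intermediates exist and by the hydroxyl outranking the aryloxy group as director once ring A is aromatic; ring B substitution at C5' only, which follows from the C2' methoxy group lying in the ring plane whereas the C1' oxygen is twisted between two ortho substituents; and survival of the C6–O bond, for which the medium is kept anhydrous and HBr is swept out with nitrogen. An α-bromine that is not eliminated can only remain on C2, where the target carries bromine in any case, so five equivalents of Br2 are consumed on either path. The methyl ether is stable to these conditions and keeps the C2' oxygen from adding to the ketone.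

Step 3
Reactants: 6 2,4-dibromo-6-(2,3-dibromo-6-methoxyphenoxy)phenol
Product: 7 2,4-dibromo-6-(2,3-dibromo-6-hydroxyphenoxy)phenol
Conditions: BBr3 (3 equiv), CH2Cl2, −78 °C to 20 °C; H2O
Reagents that add atoms: none
Why: Lewis-acid cleavage of an aryl methyl ether: BBr3 binds the methoxy oxygen and bromide attacks the methyl carbon by SN2. The diaryl ether offers no sp3 carbon for attack, the aryl bromides are inert, and the free phenol only consumes one equivalent as an aryloxyborane that hydrolyses on work-up.

Step 4
Reactants: 7 2,4-dibromo-6-(2,3-dibromo-6-hydroxyphenoxy)phenol
Product: 8 2,4-dibromo-6-(2,3,5-tribromo-6-hydroxyphenoxy)phenol (the target)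
Conditions: Br2 (1.0 equiv), AcOH, 20 °C
Reagents that add atoms: bromine, BrBr
Why: Electrophilic aromatic bromination directed by the free C2' hydroxyl, whose only open ortho or para position is C3'. C4' is meta to that hydroxyl and para only to the twisted, weakly donating diaryl ether oxygen, and ring A has no free activated position, so one equivalent should stop at the pentabromide.

## Compound list

1 | 2-bromo-6-methoxyphenol | COc1cccc(Br)c1O | starting material
2 | 2-chlorocyclohexan-1-one (racemic) | O=C1CCCCC1Cl | starting material
3 | 2-(2-bromo-6-methoxyphenoxy)cyclohexan-1-one (racemate, one enantiomer drawn) | COc1cccc(Br)c1O[C@H]1CCCCC1=O | intermediate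
4 | 2,6-dibromo-2-(2,3-dibromo-6-methoxyphenoxy)cyclohexan-1-one (mixture of stereoisomers, not isolated) | COc1ccc(Br)c(Br)c1OC1(Br)CCCC(Br)C1=O | intermediate
5 | 2-(2,3-dibromo-6-methoxyphenoxy)phenol (not isolated) | COc1ccc(Br)c(Br)c1Oc1ccccc1O | intermediate
6 | 2,4-dibromo-6-(2,3-dibromo-6-methoxyphenoxy)phenol | Oc1c(Br)cc(Br)cc1Oc1c(OC)ccc(Br)c1Br | intermediate
7 | 2,4-dibromo-6-(2,3-dibromo-6-hydroxyphenoxy)phenol | Oc1c(Br)cc(Br)cc1Oc1c(O)ccc(Br)c1Br | intermediate
8 | 2,4-dibromo-6-(2,3,5-tribromo-6-hydroxyphenoxy)phenol, also named 3,4,6-tribromo-2-(3,5-dibromo-2-hydroxyphenoxy)phenol (no stereocentre) | Oc1c(Br)cc(Br)cc1Oc1c(O)c(Br)cc(Br)c1Br | target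

## Step count and risk

Total step count: 4. Longest linear sequence: 4 steps (1 and 2 to 3, then 6, 7 and 8).

**Step 2 (key step).** Two processes are most likely to spoil it.
- Addition of bromine across the enol-ether double bond of an intermediate 2-aryloxy enone, which would leave a bromine at C5.
- Cleavage of the C6–O bond by bromide attack at the α-keto carbon before ring A is aromatic.

Both arise because the aryloxy group makes C6 at once an enol-ether carbon and an SN2-activated centre. Incomplete loss of HBr would add mixtures of partly brominated ketones.

The fallback gives up the saturated precursor and makes the ring A phenol from an aldehyde. It sets out from 1. Nucleophilic aromatic substitution on 2-fluorobenzaldehyde (O=Cc1ccccc1F; K2CO3, DMF, 120 °C) should give 2-(2-bromo-6-methoxyphenoxy)benzaldehyde F1. Baeyer–Villiger oxidation with mCPBA in CH2Cl2 should give 2-(2-bromo-6-methoxyphenoxy)phenyl formate F2, which is cleaved without isolation by K2CO3 in methanol to 2-(2-bromo-6-methoxyphenoxy)phenol F3. Br2 (3 equiv) in AcOH then substitutes C2, C4 and C5', and the fallback rejoins the route at 6.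

**Step 1.** The doubly ortho-substituted phenoxide is a slow nucleophile at a secondary carbon. This gives base-induced self-condensation, dehydrochlorination or Favorskii-type rearrangement of 2 time to compete.

The fallback replaces the α-halo ketone by an epoxide. It sets out from 1 and cyclohexene oxide (C1CCC2OC2C1). Heating with catalytic K2CO3 in DMF at 110 °C should open the epoxide from the rear and give trans-2-(2-bromo-6-methoxyphenoxy)cyclohexan-1-ol F4 as a racemate. Oxidation with Dess–Martin periodinane in CH2Cl2 brings the fallback back to the route at 3.

**Step 4.** The most likely failure is uneven consumption of the single equivalent of bromine. Further substitution at C4' or ipso attack on the fully substituted phenol rings could occur while part of the sparingly soluble 7 is still unreacted. The reactivity gap between C3' and the unwanted sites is the narrowest of the sequence, because ring B already carries two bromines.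

The fallback moves the demethylation ahead of all ring brominations, so that no late single-site bromination is needed. It sets out from 1 and follows the fallback to step 2 as far as the phenol F3. BBr3 in CH2Cl2 should then give 3-bromo-2-(2-hydroxyphenoxy)phenol F5, the same compound as A8. Br2 (4 equiv) in AcOH should substitute the four free ortho and para positions of the two hydroxyls (C2, C4, C3', C5') in one operation, and the fallback rejoins the route at 8.

## Further compounds

F1 | step 2 | 2-(2-bromo-6-methoxyphenoxy)benzaldehyde | COc1cccc(Br)c1Oc1ccccc1C=O
F2 | step 2 | 2-(2-bromo-6-methoxyphenoxy)phenyl formate | COc1cccc(Br)c1Oc1ccccc1OC=O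
F3 | step 2 | 2-(2-bromo-6-methoxyphenoxy)phenol | COc1cccc(Br)c1Oc1ccccc1O
F4 | step 1 | trans-2-(2-bromo-6-methoxyphenoxy)cyclohexan-1-ol (racemate, (1R,2R) enantiomer drawn) | COc1cccc(Br)c1O[C@@H]1CCCC[C@H]1O
F5 | step 4 | 3-bromo-2-(2-hydroxyphenoxy)phenol | Oc1ccccc1Oc1c(O)cccc1Br
A1 | alternative 1 | methyl 6-(2-methoxyphenoxy)-5-oxohexanoate | COC(=O)CCCC(=O)COc1ccccc1OC
A2 | alternative 1 | 2-(2-methoxyphenoxy)cyclohexane-1,3-dione | COc1ccccc1OC1C(=O)CCCC1=O
A3 | alternative 2 | 2,6-bis(trimethylsilyl)phenyl trifluoromethanesulfonate | C[Si](C)(C)c1cccc([Si](C)(C)C)c1OS(=O)(=O)C(F)(F)F
A4 | alternative 2 | 3-(trimethylsilyl)benzyne | C[Si](C)(C)C1=CC=CC#C1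
A5 | alternative 2 | potassium 2-methoxyphenoxide | COc1ccccc1[O-].[K+]
A6 | alternative 2 | [3-bromo-2-(2-methoxyphenoxy)phenyl]trimethylsilane | COc1ccccc1Oc1c(Br)cccc1[Si](C)(C)C
A7 | alternative 3 | 3-bromo-2-(2-formylphenoxy)benzaldehyde | O=Cc1ccccc1Oc1c(C=O)cccc1Br
A8 | alternative 3 | 3-bromo-2-(2-hydroxyphenoxy)phenol | Oc1ccccc1Oc1c(O)cccc1Br
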